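**Retrosynthetic overview**
1. Target ⇐ perbenzylated all-trans tetramer 22 (global debenzylation) ⇐ cis,cis isomer 21 (acid equilibration of both C2 centres). No biomimetic phenol coupling and no late stilbene olefination is used.
2. Ring B is cut at C2–C3 (enantioselective donor/donor carbene 1,5 C–H insertion into the benzylic C–H of an aryl 4-(benzyloxy)benzyl ether, which supplies C2 and its aryl group) and at C3–aryl (ring C aryllithium + aryl nitrile → ketimine → hydrazone → diazo).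
3. Ring C is cut the same way, with the antipodal catalyst, from ketimine 6 (nitrile 3 + arylmagnesium bromide 5).
4. Ring A (achiral benzofuran) comes from the same ketimine 6 by hydrolysis and base-mediated cyclodehydration; vinylation and a fragment-level Heck reaction place the E-stilbene in nitrile 13 before ring B exists.
5. Order of ring formation: A, then C, then B.

Assumption: Rh2(S-PTAD)4 is taken to give the (3S)-cis ring and Rh2(R-PTAD)4 the (3R)-cis ring, by analogy with simpler 2-(benzyloxy)aryl aryl diazomethanes; if the first insertion shows the opposite sense, the two antipodes are exchanged and nothing else changes.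

Abbreviations: Bn = benzyl; PBB = 4-(benzyloxy)benzyl; Rh2(S-PTAD)4 = Rh2[(S)-(1-adamantyl)(phthalimido)acetate]4. Ring A = benzofuran, ring B = stilbene-bearing dihydrobenzofuran, ring C = terminal dihydrobenzofuran.

**Step 1**
Reactants: 1 2-bromo-4,6-difluorobenzonitrile; 2 4-(benzyloxy)benzyl alcohol (2.2 equiv)
Product: 3 2-bromo-4,6-bis{[4-(benzyloxy)benzyl]oxy}benzonitrile
Conditions: NaH, THF/DMF, 0 °C to rt
Reagents that add atoms: none
Why: Twofold SNAr, in which both fluorides (ortho and para to the nitrile) are displaced far faster than the bromide and, being meta to each other, the first alkoxy group does not deactivate the second site.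

**Step 2**
Reactants: 4 1,3-bis(benzyloxy)-5-bromobenzene; 3 2-bromo-4,6-bis{[4-(benzyloxy)benzyl]oxy}benzonitrile
Product: 6 1-[3,5-bis(benzyloxy)phenyl]-1-(2-bromo-4,6-bis{[4-(benzyloxy)benzyl]oxy}phenyl)methanimine (N–H ketimine), via arylmagnesium bromide 5 (not isolated)
Conditions: Mg, THF, 65 °C; then 3, toluene, 90 °C; aq. NaHCO3 work-up
Reagents that add atoms: none
Why: Grignard addition to a nitrile stops at the N-magnesio ketimine, the linear nitrile tolerates its two ortho substituents, and the doubly ortho-substituted N–H ketimine is robust enough to isolate.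

**Step 3**
Reactants: 6 N–H ketimine
Product: 7 [3,5-bis(benzyloxy)phenyl](2-bromo-4,6-bis{[4-(benzyloxy)benzyl]oxy}phenyl)methanone
Conditions: 2 M aq. HCl, THF, 60 °C
Reagents that add atoms: water, O
Why: Acid-catalysed imine hydrolysis gives the diaryl ketone, and aryl benzyl ethers survive dilute aqueous acid.

**Step 4**
Reactants: 7 diaryl ketone
Product: 9 2-[4-(benzyloxy)phenyl]-3-[3,5-bis(benzyloxy)phenyl]-4-bromo-6-{[4-(benzyloxy)benzyl]oxy}-1-benzofuran (ring A bromide), via benzofuranol 8 (not isolated)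
Conditions: phosphazene base P4-t-Bu (1.1 equiv), toluene, 90 °C; then PPTS (cat.), 60 °C
Reagents that add atoms: none
Why: Base-mediated intramolecular aldol-type cyclodehydration, in which the carbanion of the ortho O–CH2–aryl group adds to the non-enolisable ketone and loss of water aromatises to the 2,3-diarylbenzofuran, so no stereocentre remains.

**Step 5**
Reactants: 9 ring A bromide
Product: 10 2-[4-(benzyloxy)phenyl]-3-[3,5-bis(benzyloxy)phenyl]-6-{[4-(benzyloxy)benzyl]oxy}-4-ethenyl-1-benzofuran (ring A styrene)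
Conditions: Pd(PPh3)4 (5 mol %), toluene, 105 °C
Reagents that add atoms: tributyl(vinyl)stannane, C=C[Sn](CCCC)(CCCC)CCCC
Why: Stille coupling of the aryl bromide with the vinylstannane installs the styrene handle without touching the benzyl ethers.

**Step 6**
Reactants: 11 5-bromo-2-fluorobenzonitrile; 2 4-(benzyloxy)benzyl alcohol
Product: 12 5-bromo-2-{[4-(benzyloxy)benzyl]oxy}benzonitrile
Conditions: NaH, THF, 0 °C to rt
Reagents that add atoms: none
Why: SNAr of the fluoride ortho to the nitrile, while the bromide (meta to the nitrile) is inert under these conditions.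

**Step 7**
Reactants: 10 ring A styrene; 12 5-bromo-2-{[4-(benzyloxy)benzyl]oxy}benzonitrile
Product: 13 2-{[4-(benzyloxy)benzyl]oxy}-5-[(E)-2-{2-[4-(benzyloxy)phenyl]-3-[3,5-bis(benzyloxy)phenyl]-6-{[4-(benzyloxy)benzyl]oxy}-1-benzofuran-4-yl}ethenyl]benzonitrile (ring A stilbene nitrile)
Conditions: Pd(OAc)2 (5 mol %), P(o-tol)3, NaOAc, DMF, 110 °C
Reagents that add atoms: none
Why: Heck reaction of the aryl bromide with the terminal styrene gives the E-stilbene through syn insertion and syn β-hydride elimination, the double-bond geometry being the only stereo-element formed.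

**Step 8**
Reactants: 6 N–H ketimine
Product: 14 hydrazone of ketone 7, [3,5-bis(benzyloxy)phenyl](2-bromo-4,6-bis{[4-(benzyloxy)benzyl]oxy}phenyl)methanone hydrazone
Conditions: N2H4·H2O (20 equiv), N2H4·2HCl (0.3 equiv), n-BuOH, 110 °C, Ar
Reagents that add atoms: hydrazine, NN
Why: Transimination of the N–H ketimine with hydrazine is the classical entry to hydrazones of hindered ketones because no dehydration step is needed, and copper-free material avoids N-arylation onto the ortho bromide.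

**Step 9**
Reactants: 14 hydrazone
Product: 16 (2R,3S)-cis-2-[4-(benzyloxy)phenyl]-3-[3,5-bis(benzyloxy)phenyl]-4-bromo-6-{[4-(benzyloxy)benzyl]oxy}-2,3-dihydro-1-benzofuran (ring C bromide), via diazo compound 15 (not isolated)
Conditions: MnO2 (10 equiv), CH2Cl2, 0 °C; filter; Rh2(S-PTAD)4 (1 mol %), CH2Cl2, −20 °C to rt
Reagents that add atoms: none
Why: Hydrazone dehydrogenation gives the diaryldiazomethane, and the donor/donor carbene formed on Rh2(S-PTAD)4 undergoes enantioselective 1,5 C–H insertion into the ortho benzylic ether C–H, the chiral carboxylate pocket setting C3 as S and the kinetic ring closure giving the cis (2R) ring, while the para benzylic ether cannot reach the carbene.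

**Step 10**
Reactants: 16 ring C bromide (1.15 equiv); 13 ring A stilbene nitrile
Product: 19 hydrazone in which the C=N carbon (former nitrile carbon of 13) carries C4 of the (2R,3S)-cis ring C unit, via aryllithium 17 (not isolated), via ketimine 18 (not isolated)
Conditions: t-BuLi (2.0 equiv per 16), THF, −78 °C; 13, −78 to 0 °C; AcOH (1.1 equiv); N2H4·H2O (10 equiv), EtOH, 60 °C, Ar
Reagents that add atoms: hydrazine, NN
Why: Bromine–lithium exchange, 1,2-addition of the aryllithium to the nitrile (which stops at the N-lithio ketimine) and in-pot transimination with hydrazine join ring C to the ring A stilbene fragment, and at −78 °C the existing C2 and C3 centres are not deprotonated.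

**Step 11**
Reactants: 19 hydrazone
Product: 21 perbenzylated cis-cis tetramer [ring B (2S,3R); ring C (2R,3S)], via diazo compound 20 (not isolated)
Conditions: MnO2 (10 equiv), CH2Cl2, 0 °C; filter; Rh2(R-PTAD)4 (2 mol %), CH2Cl2, −20 °C to rt
Reagents that add atoms: none
Why: The same hydrazone dehydrogenation and enantioselective 1,5 C–H insertion as in step 9 is run with the antipodal catalyst because ring B needs the opposite C3 configuration (R) with the same substituent priority pattern, catalyst control is expected to override the remote ring C centres, and the cis (2S) ring forms kinetically.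

**Step 12**
Reactants: 21 perbenzylated cis-cis tetramer
Product: 22 perbenzylated all-trans tetramer [ring B (2R,3R); ring C (2S,3S)]
Conditions: TFA (2 vol %), CH2Cl2, −20 to 0 °C
Reagents that add atoms: none
Why: Acid-catalysed epimerisation, in which reversible ionisation of each C2–O bond to a 4-alkoxybenzylic cation and reclosure by the neighbouring phenol oxygen equilibrates both C2 centres to the more stable trans rings while C3 is never touched, with stilbene protonation and ionisation of the primary benzyl ethers being much slower under these dilute conditions.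

**Step 13**
Reactants: 22 perbenzylated all-trans tetramer
Product: 23 target tetramer (CNP0135983.1)
Conditions: BCl3 (30 equiv), C6HMe5 (40 equiv), CH2Cl2, −78 °C; then H2O
Reagents that add atoms: none
Why: Lewis acid debenzylation with pentamethylbenzene as a non-basic cation scavenger cleaves all eleven benzylic C–O bonds at low temperature without hydrogenation, so the stilbene, both ring C2–O bonds and all four stereocentres are preserved.

**Compound list**
1 | 2-bromo-4,6-difluorobenzonitrile | N#Cc1c(F)cc(F)cc1Br | starting material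
2 | 4-(benzyloxy)benzyl alcohol | OCc1ccc(OCc2ccccc2)cc1 | starting material
3 | 2-bromo-4,6-bis{[4-(benzyloxy)benzyl]oxy}benzonitrile | N#Cc1c(OCc2ccc(OCc3ccccc3)cc2)cc(OCc2ccc(OCc3ccccc3)cc2)cc1Br | intermediate
4 | 1,3-bis(benzyloxy)-5-bromobenzene | Brc1cc(OCc2ccccc2)cc(OCc2ccccc2)c1 | starting material
5 | [3,5-bis(benzyloxy)phenyl]magnesium bromide | Br[Mg]c1cc(OCc2ccccc2)cc(OCc2ccccc2)c1 | intermediate
6 | 1-[3,5-bis(benzyloxy)phenyl]-1-(2-bromo-4,6-bis{[4-(benzyloxy)benzyl]oxy}phenyl)methanimine | N=C(c1cc(OCc2ccccc2)cc(OCc2ccccc2)c1)c1c(OCc2ccc(OCc3ccccc3)cc2)cc(OCc2ccc(OCc3ccccc3)cc2)cc1Br | intermediate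
7 | [3,5-bis(benzyloxy)phenyl](2-bromo-4,6-bis{[4-(benzyloxy)benzyl]oxy}phenyl)methanone | O=C(c1cc(OCc2ccccc2)cc(OCc2ccccc2)c1)c1c(OCc2ccc(OCc3ccccc3)cc2)cc(OCc2ccc(OCc3ccccc3)cc2)cc1Br | intermediate
8 | 2-[4-(benzyloxy)phenyl]-3-[3,5-bis(benzyloxy)phenyl]-4-bromo-6-{[4-(benzyloxy)benzyl]oxy}-2,3-dihydro-1-benzofuran-3-ol (racemic diastereomer mixture) | OC1(c2cc(OCc3ccccc3)cc(OCc3ccccc3)c2)C(c2ccc(OCc3ccccc3)cc2)Oc2cc(OCc3ccc(OCc4ccccc4)cc3)cc(Br)c21 | intermediate
9 | 2-[4-(benzyloxy)phenyl]-3-[3,5-bis(benzyloxy)phenyl]-4-bromo-6-{[4-(benzyloxy)benzyl]oxy}-1-benzofuran (ring A bromide) | Brc1cc(OCc2ccc(OCc3ccccc3)cc2)cc2oc(-c3ccc(OCc4ccccc4)cc3)c(-c3cc(OCc4ccccc4)cc(OCc4ccccc4)c3)c12 | intermediate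
10 | 2-[4-(benzyloxy)phenyl]-3-[3,5-bis(benzyloxy)phenyl]-6-{[4-(benzyloxy)benzyl]oxy}-4-ethenyl-1-benzofuran (ring A styrene) | C=Cc1cc(OCc2ccc(OCc3ccccc3)cc2)cc2oc(-c3ccc(OCc4ccccc4)cc3)c(-c3cc(OCc4ccccc4)cc(OCc4ccccc4)c3)c12 | intermediate
11 | 5-bromo-2-fluorobenzonitrile | N#Cc1cc(Br)ccc1F | starting material
12 | 5-bromo-2-{[4-(benzyloxy)benzyl]oxy}benzonitrile | N#Cc1cc(Br)ccc1OCc1ccc(OCc2ccccc2)cc1 | intermediate
13 | 2-{[4-(benzyloxy)benzyl]oxy}-5-[(E)-2-(ring A benzofuran-4-yl)ethenyl]benzonitrile, ring A as in 10 | N#Cc1cc(/C=C/c2cc(OCc3ccc(OCc4ccccc4)cc3)cc3oc(-c4ccc(OCc5ccccc5)cc4)c(-c4cc(OCc5ccccc5)cc(OCc5ccccc5)c4)c23)ccc1OCc1ccc(OCc2ccccc2)cc1 | intermediate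
14 | hydrazone of ketone 7 | NN=C(c1cc(OCc2ccccc2)cc(OCc2ccccc2)c1)c1c(OCc2ccc(OCc3ccccc3)cc2)cc(OCc2ccc(OCc3ccccc3)cc2)cc1Br | intermediate
15 | [3,5-bis(benzyloxy)phenyl](2-bromo-4,6-bis{[4-(benzyloxy)benzyl]oxy}phenyl)diazomethane | [N-]=[N+]=C(c1cc(OCc2ccccc2)cc(OCc2ccccc2)c1)c1c(OCc2ccc(OCc3ccccc3)cc2)cc(OCc2ccc(OCc3ccccc3)cc2)cc1Br | intermediate
16 | (2R,3S)-cis-2-[4-(benzyloxy)phenyl]-3-[3,5-bis(benzyloxy)phenyl]-4-bromo-6-{[4-(benzyloxy)benzyl]oxy}-2,3-dihydro-1-benzofuran (ring C bromide) | Brc1cc(OCc2ccc(OCc3ccccc3)cc2)cc2c1[C@H](c1cc(OCc3ccccc3)cc(OCc3ccccc3)c1)[C@H](c1ccc(OCc3ccccc3)cc1)O2 | intermediate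
17 | 4-lithio analogue of 16 (ring C aryllithium, 2R,3S) | [Li]c1cc(OCc2ccc(OCc3ccccc3)cc2)cc2c1[C@H](c1cc(OCc3ccccc3)cc(OCc3ccccc3)c1)[C@H](c1ccc(OCc3ccccc3)cc1)O2 | intermediate
18 | N–H ketimine: imine carbon (former nitrile carbon of 13) bonded to C4 of the (2R,3S)-cis ring C unit | N=C(c1cc(/C=C/c2cc(OCc3ccc(OCc4ccccc4)cc3)cc3oc(-c4ccc(OCc5ccccc5)cc4)c(-c4cc(OCc5ccccc5)cc(OCc5ccccc5)c4)c23)ccc1OCc1ccc(OCc2ccccc2)cc1)c1cc(OCc2ccc(OCc3ccccc3)cc2)cc2c1[C@H](c1cc(OCc3ccccc3)cc(OCc3ccccc3)c1)[C@H](c1ccc(OCc3ccccc3)cc1)O2 | intermediate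
19 | hydrazone corresponding to ketimine 18 | NN=C(c1cc(/C=C/c2cc(OCc3ccc(OCc4ccccc4)cc3)cc3oc(-c4ccc(OCc5ccccc5)cc4)c(-c4cc(OCc5ccccc5)cc(OCc5ccccc5)c4)c23)ccc1OCc1ccc(OCc2ccccc2)cc1)c1cc(OCc2ccc(OCc3ccccc3)cc2)cc2c1[C@H](c1cc(OCc3ccccc3)cc(OCc3ccccc3)c1)[C@H](c1ccc(OCc3ccccc3)cc1)O2 | intermediate
20 | diaryldiazomethane corresponding to hydrazone 19 | [N-]=[N+]=C(c1cc(/C=C/c2cc(OCc3ccc(OCc4ccccc4)cc3)cc3oc(-c4ccc(OCc5ccccc5)cc4)c(-c4cc(OCc5ccccc5)cc(OCc5ccccc5)c4)c23)ccc1OCc1ccc(OCc2ccccc2)cc1)c1cc(OCc2ccc(OCc3ccccc3)cc2)cc2c1[C@H](c1cc(OCc3ccccc3)cc(OCc3ccccc3)c1)[C@H](c1ccc(OCc3ccccc3)cc1)O2 | intermediate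
21 | perbenzylated cis-cis tetramer: ring B (2S,3R) with 2-[4-(benzyloxy)phenyl], C3 bonded to C4 of ring C (2R,3S), C5 bearing the (E)-ethenyl link to C4 of ring A | c1ccccc1COc1ccc(cc1)-c1oc2cc(OCc3ccc(OCc4ccccc4)cc3)cc(/C=C/c3ccc4c(c3)[C@@H](c3cc(OCc5ccc(OCc6ccccc6)cc5)cc5c3[C@H](c3cc(OCc6ccccc6)cc(OCc6ccccc6)c3)[C@H](c3ccc(OCc6ccccc6)cc3)O5)[C@@H](c3ccc(OCc5ccccc5)cc3)O4)c2c1-c1cc(OCc2ccccc2)cc(OCc2ccccc2)c1 | intermediate
22 | perbenzylated all-trans tetramer: as 21 but ring B (2R,3R) and ring C (2S,3S) | c1ccccc1COc1ccc(cc1)-c1oc2cc(OCc3ccc(OCc4ccccc4)cc3)cc(/C=C/c3ccc4c(c3)[C@@H](c3cc(OCc5ccc(OCc6ccccc6)cc5)cc5c3[C@H](c3cc(OCc6ccccc6)cc(OCc6ccccc6)c3)[C@@H](c3ccc(OCc6ccccc6)cc3)O5)[C@H](c3ccc(OCc5ccccc5)cc3)O4)c2c1-c1cc(OCc2ccccc2)cc(OCc2ccccc2)c1 | intermediate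
23 | target tetramer: ring B (2R,3R), ring C (2S,3S), E-stilbene, nine free phenols | Oc1ccc(-c2oc3cc(O)cc(/C=C/c4ccc5c(c4)[C@@H](c4cc(O)cc6c4[C@H](c4cc(O)cc(O)c4)[C@@H](c4ccc(O)cc4)O6)[C@H](c4ccc(O)cc4)O5)c3c2-c2cc(O)cc(O)c2)cc1 | target

**Totals**
Total step count: 13. Longest linear sequence: 10 steps (1, 2, 3, 4, 5, 7, 10, 11, 12, 13).

**Three steps most likely to fail**

Step 9 (the carbene carbon sits on a doubly ortho-substituted aryl ring, so carbene formation on the bulky chiral catalyst and the enantiomeric excess are uncertain). Fallback: resolution in place of asymmetric catalysis. It sets out from hydrazone 14: diazo compound 15 is made with MnO2 as before and decomposed with the small achiral catalyst Rh2(OAc)4 (CH2Cl2, 40 °C), which tolerates the two ortho substituents better than the chiral carboxylate. This gives the racemic cis ring, that is 16 together with the (2S,3R)-enantiomer of 16 F1. Preparative chiral SFC returns enantiopure 16, where the route is rejoined.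

Step 11 (late-stage insertion on the full skeleton: double asymmetric induction, a very large substrate, and possible attack of the carbene on the neighbouring 3,5-bis(benzyloxy)phenyl ring). Fallback: change the order of fragment union so that ring B is closed on a small substrate and the stilbene is made last. It sets out from 16 and uses 12 and 10. Aryllithium 17 is transmetalated with MgBr2·OEt2 to the ring C arylmagnesium bromide F2, which does not exchange with an aryl bromide. F2 is added to bromonitrile 12 (CuBr·SMe2 cat., THF, 50 °C) to give the bromo ketimine F3. Hydrazine converts F3 to the bromo hydrazone F4, MnO2 gives the bromo diazo compound F5, and Rh2(R-PTAD)4 gives the cis,cis ring B–ring C bromide F6. A Heck reaction of F6 with styrene 10 (Pd(OAc)2, P(o-tol)3, NaOAc, DMF, 110 °C) gives 21, where the route is rejoined.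

Step 12 (acid next to a stilbene, and next to an electron-rich aryl ring that could trap the ring B cation in a seven-membered Friedel–Crafts closure). Fallback: deprotect first and equilibrate under base. It sets out from 21: BCl3/C6HMe5 (CH2Cl2, −78 °C) gives the free cis,cis nonaphenol F7. In degassed MeOH with K2CO3 at 40 °C, each 2-(4-hydroxyphenyl) ring opens reversibly to a para-quinone methide phenoxide (retro-oxa-Michael) and recloses (oxa-Michael) to the trans ring, with C3 untouched. This gives the target 23 directly.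

**Further compounds**
F1 | step 9 | (2S,3R)-enantiomer of 16 | Brc1cc(OCc2ccc(OCc3ccccc3)cc2)cc2c1[C@@H](c1cc(OCc3ccccc3)cc(OCc3ccccc3)c1)[C@@H](c1ccc(OCc3ccccc3)cc1)O2
F2 | step 11 | ring C arylmagnesium bromide (4-bromomagnesio analogue of 16, 2R,3S) | Br[Mg]c1cc(OCc2ccc(OCc3ccccc3)cc2)cc2c1[C@H](c1cc(OCc3ccccc3)cc(OCc3ccccc3)c1)[C@H](c1ccc(OCc3ccccc3)cc1)O2
F3 | step 11 | bromo ketimine from F2 and 12 | N=C(c1cc(Br)ccc1OCc1ccc(OCc2ccccc2)cc1)c1cc(OCc2ccc(OCc3ccccc3)cc2)cc2c1[C@H](c1cc(OCc3ccccc3)cc(OCc3ccccc3)c1)[C@H](c1ccc(OCc3ccccc3)cc1)O2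
F4 | step 11 | bromo hydrazone corresponding to F3 | NN=C(c1cc(Br)ccc1OCc1ccc(OCc2ccccc2)cc1)c1cc(OCc2ccc(OCc3ccccc3)cc2)cc2c1[C@H](c1cc(OCc3ccccc3)cc(OCc3ccccc3)c1)[C@H](c1ccc(OCc3ccccc3)cc1)O2
F5 | step 11 | bromo diazo compound corresponding to F4 | [N-]=[N+]=C(c1cc(Br)ccc1OCc1ccc(OCc2ccccc2)cc1)c1cc(OCc2ccc(OCc3ccccc3)cc2)cc2c1[C@H](c1cc(OCc3ccccc3)cc(OCc3ccccc3)c1)[C@H](c1ccc(OCc3ccccc3)cc1)O2
F6 | step 11 | cis,cis ring B–ring C bromide: ring B (2S,3R) 5-bromo, ring C (2R,3S) | Brc1ccc2c(c1)[C@@H](c1cc(OCc3ccc(OCc4ccccc4)cc3)cc3c1[C@H](c1cc(OCc4ccccc4)cc(OCc4ccccc4)c1)[C@H](c1ccc(OCc4ccccc4)cc1)O3)[C@@H](c1ccc(OCc3ccccc3)cc1)O2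
F7 | step 12 | free cis,cis nonaphenol (C2 epimer of the target in rings B and C) | Oc1ccc(-c2oc3cc(O)cc(/C=C/c4ccc5c(c4)[C@@H](c4cc(O)cc6c4[C@H](c4cc(O)cc(O)c4)[C@H](c4ccc(O)cc4)O6)[C@@H](c4ccc(O)cc4)O5)c3c2-c2cc(O)cc(O)c2)cc1
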